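**Retrosynthetic overview**

- The target is reached by fluoride desilylation of its 4-hydroxyphenyl oxygen; nothing else changes in the last step.
- The strategy rests on ring A: C1 bears CO2Me, C2 and C4 bear OH, C3 and C5 bear prenyl, and C6 bears the 2-arylethyl group. This meta-dioxygenated benzoate is the folded form of a nine-carbon chain with an ester at C1 and ketones at C3, C5 and C7. Cutting ring A bond C1–C6 (chain C2–C7) opens the only ring formed to a 4,6-diprenyl-3,5,7-trioxo-9-arylnonanoate.
- The triketo ester is cut at chain C6–C7: trianion of a 4-prenyl-3,5-dioxo ester plus the N-methoxy-N-methylamide of the silylated 3-arylpropanoic acid.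
- The diketo ester is cut at C4–C5: dianion of methyl 7-methyl-3-oxooct-6-enoate (methyl acetoacetate plus prenyl bromide) plus the N-methoxy-N-methylamide of 5-methylhex-4-enoic acid. Both prenyl groups therefore enter as chain carbons and none by aromatic substitution.

Key step: step 7

Remark on the chemistry: the target has no stereocentre; the open-chain di- and triketo esters are keto–enol mixtures with configurationally labile C4 and C6 and are drawn without configuration. The phenol is carried as a triisopropylsilyl ether, chosen over a tert-butyldimethylsilyl ether because it should better withstand lithium polyenolates and carbonate in methanol, and it leaves with fluoride just the same.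

**Route**

Step 1
Reactants: 1 methyl acetoacetate; 2 prenyl bromide (1-bromo-3-methylbut-2-ene)
Product: 4 methyl 7-methyl-3-oxooct-6-enoate, via dilithium dianion 3 (not isolated)
Conditions: LiN(i-Pr)2 (2.1 equiv), THF, 0 °C; then 2, 0 °C to rt; AcOH quench
Reagents that add atoms: none
Why: γ-Alkylation of a β-keto ester dianion: the terminal carbanion, stabilised by one carbonyl only, is the more nucleophilic site and displaces bromide at the primary allylic carbon (SN2), leaving C2 untouched.

Step 2
Reactants: 5 5-methylhex-4-enoic acid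
Product: 7 N-methoxy-N,5-dimethylhex-4-enamide, via acyl imidazolide 6 (not isolated)
Conditions: CDI, CH2Cl2, rt; then MeNH(OMe)·HCl, rt
Reagents that add atoms: N,O-dimethylhydroxylamine hydrochloride, CNOC.Cl
Why: Amide formation through the acyl imidazolide (carbonyldiimidazole activation) gives the Weinreb amide under neutral conditions that leave the trisubstituted alkene alone.

Step 3
Reactants: 4 methyl 7-methyl-3-oxooct-6-enoate; 7 N-methoxy-N,5-dimethylhex-4-enamide
Product: 9 methyl 9-methyl-4-(3-methylbut-2-enyl)-3,5-dioxodec-8-enoate (keto–enol mixture), via dilithium dianion 8 (not isolated)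
Conditions: 4, LiN(i-Pr)2 (2.2 equiv), THF, −78 to 0 °C; then 7 (0.6 equiv), −78 to 0 °C; AcOH, −78 °C
Reagents that add atoms: none
Why: Claisen-type C-acylation of a β-keto ester dianion at its γ-carbon by a Weinreb amide, whose chelated tetrahedral adduct frees the new ketone only on quench so that over-addition is excluded; the excess dianion covers loss by proton transfer, and the new centre at C4 is enolisable and uncontrolled.

Step 4
Reactants: 10 methyl 3-(4-hydroxyphenyl)propanoate
Product: 11 methyl 3-[4-(triisopropylsilyloxy)phenyl]propanoate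
Conditions: i-Pr3SiCl, imidazole, DMF, rt
Reagents that add atoms: triisopropylsilyl chloride, CC(C)[Si](Cl)(C(C)C)C(C)C
Why: Imidazole-promoted O-silylation of a phenol masks the only acidic OH before polyanion chemistry.

Step 5
Reactants: 11 methyl 3-[4-(triisopropylsilyloxy)phenyl]propanoate
Product: 12 N-methoxy-N-methyl-3-[4-(triisopropylsilyloxy)phenyl]propanamide
Conditions: MeNH(OMe)·HCl, i-PrMgCl, THF, −20 to 0 °C
Reagents that add atoms: N,O-dimethylhydroxylamine hydrochloride, CNOC.Cl
Why: Direct aminolysis of the methyl ester by the chloromagnesium amide of N,O-dimethylhydroxylamine (Weinreb amide synthesis from an ester) at low temperature, which the aryl silyl ether tolerates.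

Step 6
Reactants: 9 methyl 9-methyl-4-(3-methylbut-2-enyl)-3,5-dioxodec-8-enoate; 12 N-methoxy-N-methyl-3-[4-(triisopropylsilyloxy)phenyl]propanamide
Product: 14 methyl 4,6-bis(3-methylbut-2-enyl)-3,5,7-trioxo-9-[4-(triisopropylsilyloxy)phenyl]nonanoate (keto–enol mixture), via trilithium trianion 13 (not isolated)
Conditions: 9, LiN(i-Pr)2 (3.2 equiv), THF, −78 to 0 °C; then 12 (0.8 equiv), −78 to −20 °C; AcOH, −78 °C; used without chromatography
Reagents that add atoms: none
Why: Polyketide chain extension by Claisen-type C-acylation of a diketo ester trianion: the terminal carbon C6, stabilised by one carbonyl only, is the most nucleophilic of the three enolate sites, and the chelated Weinreb adduct releases the third ketone only on the acetic acid quench, so the product is not consumed by proton transfer; the new centre at C6 is enolisable and uncontrolled.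

Step 7
Reactants: 14 methyl 4,6-bis(3-methylbut-2-enyl)-3,5,7-trioxo-9-[4-(triisopropylsilyloxy)phenyl]nonanoate
Product: 16 methyl 2,4-dihydroxy-3,5-bis(3-methylbut-2-enyl)-6-{2-[4-(triisopropylsilyloxy)phenyl]ethyl}benzoate, via cyclic aldol adduct 15 (not isolated)
Conditions: K2CO3, MeOH/CH2Cl2, 0 °C to rt; then AcOH to pH 6
Reagents that add atoms: none
Why: Carbonate removes a proton from chain C2, the only unsubstituted carbon between two carbonyl groups, and this β-keto ester enolate adds to the C7 ketone to form ring A bond C1–C6 (chain C2–C7); Knoevenagel-type loss of water from adduct 15 and enolisation of the C3 and C5 ketones then give the benzene ring, which makes the sequence irreversible. The closest known reaction type is the biomimetic aldol cyclisation–aromatisation of 3,5,7-trioxo esters to resorcylates (an intramolecular Knoevenagel condensation). The single ring closes in a 6-exo-trig aldol mode, which the ring-closure rules for enolates allow whether the delocalised enolate is counted as enolexo through the ester carbonyl or enolendo through the C3 ketone. No stereocentre remains, since the labile centres at C4 and C6 and the carbinol carbon of 15 all become sp2. The step must prefer the C2-to-C7 aldol over the C6-to-C1 Claisen closure, the C8-to-C3 aldol and O-acylation to a pyranone: C2 is far more acidic than the singly activated C8, Claisen attack by C6 would create a quaternary carbon that cannot aromatise and stays reversible, and a weak non-chelating base in a protic medium is known to favour the aldol mode. The alkyl groups at C4 and C6 should also lower the enol content of the diketone units so that C7 remains a reactive ketone, and any silyl loss here would only deliver the target early.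

Step 8
Reactants: 16 methyl 2,4-dihydroxy-3,5-bis(3-methylbut-2-enyl)-6-{2-[4-(triisopropylsilyloxy)phenyl]ethyl}benzoate
Product: 17 methyl 2,4-dihydroxy-6-[2-(4-hydroxyphenyl)ethyl]-3,5-bis(3-methylbut-2-enyl)benzoate (CNP0133671.0)
Conditions: Bu4NF, AcOH, THF, 0 °C
Reagents that add atoms: none
Why: Fluoride cleavage of an aryl silyl ether; buffering with acetic acid keeps the ortho-prenyl phenols away from strong base and strong acid, so that neither ester cleavage nor chroman formation is expected.

**Compound list**

1 | methyl acetoacetate | COC(=O)CC(C)=O | starting material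
2 | prenyl bromide (1-bromo-3-methylbut-2-ene) | CC(C)=CCBr | starting material
3 | dilithium dianion of methyl acetoacetate | COC([O-])=CC([O-])=C.[Li+].[Li+] | intermediate
4 | methyl 7-methyl-3-oxooct-6-enoate | COC(=O)CC(=O)CCC=C(C)C | intermediate
5 | 5-methylhex-4-enoic acid | CC(C)=CCCC(=O)O | starting material
6 | 1-(imidazol-1-yl)-5-methylhex-4-en-1-one (acyl imidazolide of 5) | CC(C)=CCCC(=O)n1ccnc1 | intermediate
7 | N-methoxy-N,5-dimethylhex-4-enamide | CON(C)C(=O)CCC=C(C)C | intermediate
8 | dilithium dianion of 4 (C2 and C4 deprotonated) | COC([O-])=CC([O-])=CCC=C(C)C.[Li+].[Li+] | intermediate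
9 | methyl 9-methyl-4-(3-methylbut-2-enyl)-3,5-dioxodec-8-enoate (keto–enol mixture, C4 labile) | COC(=O)CC(=O)C(CC=C(C)C)C(=O)CCC=C(C)C | intermediate
10 | methyl 3-(4-hydroxyphenyl)propanoate | COC(=O)CCc1ccc(O)cc1 | starting material
11 | methyl 3-[4-(triisopropylsilyloxy)phenyl]propanoate | COC(=O)CCc1ccc(O[Si](C(C)C)(C(C)C)C(C)C)cc1 | intermediate
12 | N-methoxy-N-methyl-3-[4-(triisopropylsilyloxy)phenyl]propanamide | CON(C)C(=O)CCc1ccc(O[Si](C(C)C)(C(C)C)C(C)C)cc1 | intermediate
13 | trilithium trianion of 9 (C2, C4 and C6 deprotonated) | COC([O-])=CC([O-])=C(CC=C(C)C)C([O-])=CCC=C(C)C.[Li+].[Li+].[Li+] | intermediate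
14 | methyl 4,6-bis(3-methylbut-2-enyl)-3,5,7-trioxo-9-[4-(triisopropylsilyloxy)phenyl]nonanoate (keto–enol mixture, C4 and C6 labile) | COC(=O)CC(=O)C(CC=C(C)C)C(=O)C(CC=C(C)C)C(=O)CCc1ccc(O[Si](C(C)C)(C(C)C)C(C)C)cc1 | intermediate
15 | methyl 2-hydroxy-3,5-bis(3-methylbut-2-enyl)-4,6-dioxo-2-{2-[4-(triisopropylsilyloxy)phenyl]ethyl}cyclohexane-1-carboxylate (mixture of diastereomers and enol forms) | COC(=O)C1C(=O)C(CC=C(C)C)C(=O)C(CC=C(C)C)C1(O)CCc1ccc(O[Si](C(C)C)(C(C)C)C(C)C)cc1 | intermediate
16 | methyl 2,4-dihydroxy-3,5-bis(3-methylbut-2-enyl)-6-{2-[4-(triisopropylsilyloxy)phenyl]ethyl}benzoate | COC(=O)c1c(O)c(CC=C(C)C)c(O)c(CC=C(C)C)c1CCc1ccc(O[Si](C(C)C)(C(C)C)C(C)C)cc1 | intermediate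
17 | methyl 2,4-dihydroxy-6-[2-(4-hydroxyphenyl)ethyl]-3,5-bis(3-methylbut-2-enyl)benzoate | COC(=O)c1c(O)c(CC=C(C)C)c(O)c(CC=C(C)C)c1CCc1ccc(O)cc1 | target

**Step count**

Total steps: 8. Longest linear sequence: 5 steps (steps 1, 3, 6, 7, 8; equally steps 4, 5, 6, 7, 8).

**Steps most likely to fail, with fallbacks**

Step 7. The ring closure may lose to other modes: Claisen-type attack or O-acylation at the ester carbonyl, methanolysis (retro-Claisen cleavage) of the 2-alkyl-1,3-diketone units, or stalled dehydration of the aldol adduct. The fallback masks the ester carbon as a 1,3-dioxin-4-one, so that only the aldol mode is left. It sets out from acid 5 through its imidazolide 6. C-acylation of Meldrum's acid with 6 (pyridine, CH2Cl2) should give 5-(1-hydroxy-5-methylhex-4-enylidene)-2,2-dimethyl-1,3-dioxane-4,6-dione F1. Heating F1 with acetone in toluene (loss of CO2, capture of the acylketene by acetone) should give 2,2-dimethyl-6-(4-methylpent-3-enyl)-4H-1,3-dioxin-4-one F2. LiN(SiMe3)2 (THF, −78 °C) converts F2 into the lithium dienolate of the dioxinone F3, which a second portion of 6 acylates at the γ-carbon to give 2,2-dimethyl-6-[6-methyl-1-(3-methylbut-2-enyl)-2-oxohept-5-enyl]-4H-1,3-dioxin-4-one F4. LiN(i-Pr)2 (2.2 equiv) turns F4 into the dilithium dianion of the keto-dioxinone F5, and amide 12 acylates its terminal carbon to give 6-{1,3-bis(3-methylbut-2-enyl)-2,4-dioxo-6-[4-(triisopropylsilyloxy)phenyl]hexyl}-2,2-dimethyl-4H-1,3-dioxin-4-one F6. Et3N in CH2Cl2 (or Cs2CO3) should then effect aldol cyclisation and aromatisation to 7-hydroxy-2,2-dimethyl-6,8-bis(3-methylbut-2-enyl)-5-{2-[4-(triisopropylsilyloxy)phenyl]ethyl}-4H-1,3-benzodioxin-4-one F7. NaOMe in MeOH at 0 °C opens the dioxinone ring to the methyl ester with loss of acetone, and the fallback comes back to the route at 16.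

Step 6. The strongly basic trianion may take a proton from the α-CH2 of the amide instead of adding to it, attack by the hindered secondary carbanion may be slow, and the freed triketo ester may cyclise without control during work-up. The fallback replaces the acylation by an aldol addition and oxidation. It sets out from amide 12 and diketo ester 9. Reduction of 12 with i-Bu2AlH (THF, −78 °C) should give 3-[4-(triisopropylsilyloxy)phenyl]propanal F8. Trianion 13 adds to this more electrophilic partner at −78 °C to give methyl 7-hydroxy-4,6-bis(3-methylbut-2-enyl)-3,5-dioxo-9-[4-(triisopropylsilyloxy)phenyl]nonanoate F9 as a mixture of diastereomers. Dess–Martin periodinane (1.1 equiv, NaHCO3, CH2Cl2, 0 °C) oxidises the secondary alcohol, and the fallback comes back to the route at 14.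

Step 3. Acylation at the substituted γ-carbon may be sluggish and lose to enolisation of the amide, and the diketo ester may lactonise to a 4-hydroxy-2-pyranone on handling. The fallback forms the C4–C5 bond with the unhindered dianion and brings in the C4 prenyl group afterwards. It sets out from methyl acetoacetate 1 and amide 7. Dianion 3 is acylated by 7 (THF, −78 to 0 °C) to give methyl 9-methyl-3,5-dioxodec-8-enoate F10. Its most acidic carbon, C4 between the two ketones, is alkylated with one equivalent of prenyl bromide 2 (K2CO3, acetone, rt), and the fallback comes back to the route at 9.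

**Further compounds**

F1 | step 7 | 5-(1-hydroxy-5-methylhex-4-enylidene)-2,2-dimethyl-1,3-dioxane-4,6-dione | CC(C)=CCCC(O)=C1C(=O)OC(C)(C)OC1=O
F2 | step 7 | 2,2-dimethyl-6-(4-methylpent-3-enyl)-4H-1,3-dioxin-4-one | CC(C)=CCCC1=CC(=O)OC(C)(C)O1
F3 | step 7 | lithium dienolate of F2 | [Li+].[O-]C1=CC(=CCC=C(C)C)OC(C)(C)O1
F4 | step 7 | 2,2-dimethyl-6-[6-methyl-1-(3-methylbut-2-enyl)-2-oxohept-5-enyl]-4H-1,3-dioxin-4-one | CC(C)=CCCC(=O)C(CC=C(C)C)C1=CC(=O)OC(C)(C)O1
F5 | step 7 | dilithium dianion of F4 | [Li+].[Li+].[O-]C1=CC(=C(CC=C(C)C)C([O-])=CCC=C(C)C)OC(C)(C)O1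
F6 | step 7 | 6-{1,3-bis(3-methylbut-2-enyl)-2,4-dioxo-6-[4-(triisopropylsilyloxy)phenyl]hexyl}-2,2-dimethyl-4H-1,3-dioxin-4-one | CC(C)=CCC(C(=O)C(CC=C(C)C)C1=CC(=O)OC(C)(C)O1)C(=O)CCc1ccc(O[Si](C(C)C)(C(C)C)C(C)C)cc1
F7 | step 7 | 7-hydroxy-2,2-dimethyl-6,8-bis(3-methylbut-2-enyl)-5-{2-[4-(triisopropylsilyloxy)phenyl]ethyl}-4H-1,3-benzodioxin-4-one | CC1(C)OC(=O)c2c(O1)c(CC=C(C)C)c(O)c(CC=C(C)C)c2CCc1ccc(O[Si](C(C)C)(C(C)C)C(C)C)cc1
F8 | step 6 | 3-[4-(triisopropylsilyloxy)phenyl]propanal | O=CCCc1ccc(O[Si](C(C)C)(C(C)C)C(C)C)cc1
F9 | step 6 | methyl 7-hydroxy-4,6-bis(3-methylbut-2-enyl)-3,5-dioxo-9-[4-(triisopropylsilyloxy)phenyl]nonanoate | COC(=O)CC(=O)C(CC=C(C)C)C(=O)C(CC=C(C)C)C(O)CCc1ccc(O[Si](C(C)C)(C(C)C)C(C)C)cc1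
F10 | step 3 | methyl 9-methyl-3,5-dioxodec-8-enoate | COC(=O)CC(=O)CC(=O)CCC=C(C)C
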